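**Plan** (labdane numbering: ring A = C1–C5 and C10, ring B = C5–C10, side chain C11–C16)
1. Retrosynthesis: the acetate and free acid are set last, the C2 oxygen goes back to a ring-A enol ether and one C4 methyl to a formyl helper; ring A is then cut at C3–C4 and C5–C10, which opens ring B as well; the chain is cut at C1–C2 (Stille), at C10–C20 with C10≡C1 (alkyne methylalumination) and at C9–C11 (hydrazone alkylation).
2. Enabling feature: ring A carries its only oxygen on C2, and C5–C10 is the ring-fusion bond, so a 2-alkoxydiene C3=C2–C1=C10 and a dienophile C4=C5, joined by the C6–C9 chain, give rings A and B in one intramolecular Diels–Alder step.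
3. Forward: an iodide (C11–C16) and geranial (C4–C10, C17–C19) are joined at C9; the C10 aldehyde becomes an alkyne, then an (E)-iodoalkene (adds C20, C1); allylic oxidation gives the C18 enal; Stille coupling adds C2 and C3; the cycloaddition closes both rings; Wolff–Kishner reduction removes the helper; reduction and acetylation finish.
4. Stereochemistry: C13 from methyl hydrogen (R)-3-methylglutarate; C9 from the RAMP auxiliary; C5 and C10 from the endo, chair-tethered cycloaddition under control of C9; C2 from hydride attack anti to the two axial methyl groups.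

Key step: step 10

Assumption: geranial is used as the single (2E) isomer, which is sold as such or made from geraniol with MnO2.

**Step 1**
Reactants: 1 methyl hydrogen (R)-3-methylglutarate
Product: 2 methyl (3R)-5-hydroxy-3-methylpentanoate
Conditions: BH3·SMe2 (1.1 equiv), THF, 0 °C to rt; then H2O
Reagents that add atoms: none
Why: Chemoselective borane reduction of a carboxylic acid beside a methyl ester (acyloxyborane pathway) should give the hydroxy ester with the stereocentre untouched; it is used at once to avoid lactonisation.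

**Step 2**
Reactants: 2 methyl (3R)-5-hydroxy-3-methylpentanoate
Product: 3 methyl (3S)-5-iodo-3-methylpentanoate
Conditions: I2, PPh3, imidazole, CH2Cl2, 0 °C to rt
Reagents that add atoms: iodine [I][I]
Why: Appel-type (Garegg–Samuelsson) iodination by SN2 displacement of the alkoxyphosphonium group at the primary carbon; the stereocentre is not involved (R becomes S only through the priority of the iodoethyl branch).

**Step 3**
Reactants: 4 geranial; 5 RAMP [(2R)-1-amino-2-(methoxymethyl)pyrrolidine]
Product: 6 (2R)-N-[(1E,2E)-3,7-dimethylocta-2,6-dien-1-ylidene]-2-(methoxymethyl)pyrrolidin-1-amine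
Conditions: neat, 0 °C to rt, 4 Å molecular sieves
Reagents that add atoms: none
Why: Condensation of the enal with the N-aminopyrrolidine gives the (E)-hydrazone (first stage of the Enders RAMP hydrazone method); no stereocentre is formed.

**Step 4**
Reactants: 6 geranial RAMP hydrazone; 3 methyl (3S)-5-iodo-3-methylpentanoate
Product: 8 methyl (3R,6S)-6-[(E)-{[(2R)-2-(methoxymethyl)pyrrolidin-1-yl]imino}methyl]-3,11-dimethyl-7-methylidenedodec-10-enoate, via lithium aza-dienolate 7 (not isolated)
Conditions: LiN(i-Pr)2 (1.1 equiv), THF, 0 °C; then 3, −100 °C to −20 °C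
Reagents that add atoms: none
Why: Enders RAMP hydrazone alkylation in its deconjugative form: the γ-methyl group syn to the C=N is deprotonated and the 1-azapentadienyl lithium 7 is alkylated at the α-carbon by the primary iodide (SN2), which moves the double bond to C8=C17 and creates C9; the methoxymethyl-chelated lithium leaves one face of the (E)-C=C–N unit open, and with RAMP that face should give the 6S (C9) configuration.

**Step 5**
Reactants: 8 alkylated hydrazone
Product: 9 methyl (3R,6S)-6-formyl-3,11-dimethyl-7-methylidenedodec-10-enoate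
Conditions: saturated aq. oxalic acid, Et2O, rt (two phases)
Reagents that add atoms: water O
Why: Mild two-phase acidic hydrazone hydrolysis should free the aldehyde and return RAMP to the aqueous phase without epimerising C9 or moving the β,γ-double bond into conjugation; the aldehyde is taken on at once.

**Step 6**
Reactants: 9 aldehyde
Product: 10 methyl (3R,6S)-6-ethynyl-3,11-dimethyl-7-methylidenedodec-10-enoate
Conditions: dimethyl (diazomethyl)phosphonate, KOt-Bu, THF, −78 °C to −30 °C
Reagents that add atoms: dimethyl (diazomethyl)phosphonate COP(=O)(OC)C=[N+]=[N-]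
Why: Seyferth–Gilbert homologation (phosphonate addition, loss of dimethyl phosphate and nitrogen, 1,2-hydride shift of the alkylidene carbene) turns CHO into C≡CH at low temperature, where the weakly basic reagent should neither epimerise C9 nor attack the ester.

**Step 7**
Reactants: 10 alkyne
Product: 12 methyl (3R,6S)-6-[(1E)-1-iodoprop-1-en-2-yl]-3,11-dimethyl-7-methylidenedodec-10-enoate, via alkenyldimethylalane 11 (not isolated)
Conditions: AlMe3 (3 equiv), Cp2ZrCl2 (0.25 equiv), H2O (1.5 equiv), CH2Cl2, −25 °C; then I2, THF, −25 °C to 0 °C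
Reagents that add atoms: trimethylaluminium C[Al](C)C; iodine [I][I]
Why: Negishi zirconium-catalysed syn-carboalumination (water-accelerated variant) puts the methyl group (C20) on the internal alkyne carbon and aluminium on the terminal one, and iodinolysis with retention gives the (E)-iodoalkene; di- and trisubstituted alkenes do not react and the short cold protocol spares the ester.

**Step 8**
Reactants: 12 iodoalkene
Product: 14 methyl (3R,6S,10E)-6-[(1E)-1-iodoprop-1-en-2-yl]-3,11-dimethyl-7-methylidene-12-oxododec-10-enoate, via allylic alcohol 13 (not isolated)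
Conditions: SeO2 (0.3 equiv), t-BuOOH (3 equiv), salicylic acid (0.1 equiv), CH2Cl2, rt; filtration; then MnO2, CH2Cl2, rt
Reagents that add atoms: selenium dioxide O=[Se]=O; tert-butyl hydroperoxide CC(C)(C)OO
Why: Riley allylic oxidation with catalytic SeO2 (ene reaction, then 2,3-sigmatropic shift) attacks the most electron-rich trisubstituted alkene at its (E)-methyl group, the 1,1-disubstituted and iodo-substituted alkenes being slower; MnO2 then converges allylic alcohol 13 on the (E)-enal.

**Step 9**
Reactants: 14 iodo enal; 15 tributyl(1-ethoxyvinyl)stannane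
Product: 16 methyl (3R,6S,10E)-6-[(2E)-4-ethoxypenta-2,4-dien-2-yl]-3,11-dimethyl-7-methylidene-12-oxododec-10-enoate
Conditions: Pd(PPh3)4 (5 mol%), CuI (10 mol%), DMF, rt, dark; Et3N-treated silica
Reagents that add atoms: none
Why: Stille coupling of the alkenyl iodide with the α-ethoxyvinyl stannane goes with retention of the (E)-geometry and gives the 2-ethoxy-1,3-diene under neutral conditions that spare the enal; the acid-labile diene is used directly.

**Step 10**
Reactants: 16 trienal with 2-ethoxydiene
Product: 17 methyl (3R)-5-[(1S,4aR,5R,8aR)-7-ethoxy-5-formyl-5,8a-dimethyl-2-methylidene-1,2,3,4,4a,5,6,8a-octahydronaphthalen-1-yl]-3-methylpentanoate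
Conditions: Me2AlCl (2.2 equiv), CH2Cl2, −78 °C to −20 °C; Et3N, then aq. NaHCO3
Reagents that add atoms: none
Why: Me2AlCl binds the formyl oxygen of the (E)-2-methyl enal and lowers its LUMO toward the electron-rich 2-ethoxydiene, so that a concerted, asynchronous intramolecular [4+2] cycloaddition (C5–C10 leading) forms C3–C4 and C5–C10. The closest known reaction type is the Lewis-acid-promoted type 1 intramolecular Diels–Alder reaction of 2-methyldeca-2,8,10-trienals, which gives trans-fused octalin carbaldehydes with a quaternary formyl-bearing carbon. Ring A closes as the cycloadduct ring itself (six-membered, both new bonds in it), and ring B closes through the C5–C10 bond in the fused mode, 6-exo with respect to both C4=C5 and C10=C1, with the C6–C9 tether in a chair. C5 and C10 are set trans by the endo transition state (formyl under the diene, tether and 2-methyl group exo) acting on the (E)-enal and the (E)-diene, which places H-5 opposite the inside methyl group of C10; C4 (formyl cis to H-5) follows from suprafacial addition to the (E)-enal and is erased in step 11. The absolute sense at C5 and C10 is relayed from C9, whose side chain takes the equatorial position of the chair-like forming ring B, so that the dienophile reaches only one face of the diene. The step therefore needs endo over exo selectivity and π-facial selectivity, secured by the aluminium-bound formyl group and by the C9 substituent, while the regiochemistry is fixed by the tether although C3–C4 is not the electronically preferred pairing of a 2-alkoxydiene.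

**Step 11**
Reactants: 17 cycloadduct
Product: 20 (3R)-3-methyl-5-[(1S,4aS,8aS)-5,5,8a-trimethyl-2-methylidene-7-oxodecahydronaphthalen-1-yl]pentanoic acid, via aldehyde hydrazone 18 (not isolated), via enol ether acid 19 (not isolated)
Conditions: N2H4·H2O, diethylene glycol, 120 °C; KOH, 200 °C (H2O and excess N2H4 distilled off); then 1 M HCl, THF, rt
Reagents that add atoms: potassium hydroxide [K+].[OH-]; water O
Why: Wolff–Kishner reduction (Huang–Minlon procedure) of the non-enolisable neopentyl aldehyde via hydrazone 18 turns the formyl helper into the second C4 methyl group, so C4 is no longer a stereocentre, while KOH saponifies the ester; the enol ether and exocyclic alkene are base-stable, and the acidic work-up hydrolyses enol ether 19 to the C2 ketone.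

**Step 12**
Reactants: 20 keto acid
Product: 21 (3R)-5-[(1S,4aS,7R,8aS)-7-hydroxy-5,5,8a-trimethyl-2-methylidenedecahydronaphthalen-1-yl]-3-methylpentanoic acid
Conditions: LiBH(s-Bu)3 (2.5 equiv), THF, −78 °C; aq. NH4Cl, then 1 M HCl
Reagents that add atoms: none
Why: After the first equivalent deprotonates the acid, the bulky trialkylborohydride adds to the C2 ketone from the α-face (equatorial trajectory), because the axial β-trajectory is blocked by the syn-axial methyl groups on C4 and C10; this should give the axial 2β (7R) alcohol.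

**Step 13**
Reactants: 21 hydroxy acid
Product: 23 (3R)-5-[(1S,4aS,7R,8aS)-7-(acetyloxy)-5,5,8a-trimethyl-2-methylidenedecahydronaphthalen-1-yl]-3-methylpentanoic acid, via mixed anhydride 22 (not isolated)
Conditions: Ac2O (5 equiv), DMAP (0.5 equiv), pyridine, 40 °C; then H2O, THF, rt
Reagents that add atoms: acetic anhydride CC(=O)OC(C)=O
Why: DMAP-catalysed acyl transfer (Steglich-type, through the N-acetylpyridinium ion) esterifies the hindered axial alcohol with retention; the acid is converted for the time being into mixed anhydride 22, which water cleaves at the acetyl carbonyl while the secondary acetate stays.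

**Compound list**
1 | methyl hydrogen (R)-3-methylglutarate [(3R)-5-methoxy-3-methyl-5-oxopentanoic acid] | OC(=O)C[C@@H](C)CC(=O)OC | starting material
2 | methyl (3R)-5-hydroxy-3-methylpentanoate | OCC[C@@H](C)CC(=O)OC | intermediate
3 | methyl (3S)-5-iodo-3-methylpentanoate | ICC[C@@H](C)CC(=O)OC | intermediate
4 | geranial [(2E)-3,7-dimethylocta-2,6-dienal] | CC(C)=CCC/C(C)=C/C=O | starting material
5 | RAMP [(2R)-1-amino-2-(methoxymethyl)pyrrolidine] | COC[C@H]1CCCN1N | starting material
6 | (2R)-N-[(1E,2E)-3,7-dimethylocta-2,6-dien-1-ylidene]-2-(methoxymethyl)pyrrolidin-1-amine | COC[C@H]1CCCN1/N=C/C=C(\C)CCC=C(C)C | intermediate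
7 | lithium aza-dienolate of 6 (N-lithio (E)-dienamide with C8=C17 methylene) | COC[C@H]1CCCN1N([Li])/C=C/C(=C)CCC=C(C)C | intermediate
8 | methyl (3R,6S)-6-[(E)-{[(2R)-2-(methoxymethyl)pyrrolidin-1-yl]imino}methyl]-3,11-dimethyl-7-methylidenedodec-10-enoate | COC[C@H]1CCCN1/N=C/[C@@H](CC[C@@H](C)CC(=O)OC)C(=C)CCC=C(C)C | intermediate
9 | methyl (3R,6S)-6-formyl-3,11-dimethyl-7-methylidenedodec-10-enoate | O=C[C@@H](CC[C@@H](C)CC(=O)OC)C(=C)CCC=C(C)C | intermediate
10 | methyl (3R,6S)-6-ethynyl-3,11-dimethyl-7-methylidenedodec-10-enoate | C#C[C@@H](CC[C@@H](C)CC(=O)OC)C(=C)CCC=C(C)C | intermediate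
11 | (E)-alkenyldimethylalane from 10 (methyl on C10, AlMe2 on C1) | C[Al](C)/C=C(\C)[C@@H](CC[C@@H](C)CC(=O)OC)C(=C)CCC=C(C)C | intermediate
12 | methyl (3R,6S)-6-[(1E)-1-iodoprop-1-en-2-yl]-3,11-dimethyl-7-methylidenedodec-10-enoate | I/C=C(\C)[C@@H](CC[C@@H](C)CC(=O)OC)C(=C)CCC=C(C)C | intermediate
13 | methyl (3R,6S,10E)-12-hydroxy-6-[(1E)-1-iodoprop-1-en-2-yl]-3,11-dimethyl-7-methylidenedodec-10-enoate | I/C=C(\C)[C@@H](CC[C@@H](C)CC(=O)OC)C(=C)CC/C=C(\C)CO | intermediate
14 | methyl (3R,6S,10E)-6-[(1E)-1-iodoprop-1-en-2-yl]-3,11-dimethyl-7-methylidene-12-oxododec-10-enoate | I/C=C(\C)[C@@H](CC[C@@H](C)CC(=O)OC)C(=C)CC/C=C(\C)C=O | intermediate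
15 | tributyl(1-ethoxyvinyl)stannane | CCCC[Sn](CCCC)(CCCC)C(=C)OCC | starting material
16 | methyl (3R,6S,10E)-6-[(2E)-4-ethoxypenta-2,4-dien-2-yl]-3,11-dimethyl-7-methylidene-12-oxododec-10-enoate | C=C(OCC)/C=C(\C)[C@@H](CC[C@@H](C)CC(=O)OC)C(=C)CC/C=C(\C)C=O | intermediate
17 | methyl (3R)-5-[(1S,4aR,5R,8aR)-7-ethoxy-5-formyl-5,8a-dimethyl-2-methylidene-1,2,3,4,4a,5,6,8a-octahydronaphthalen-1-yl]-3-methylpentanoate (trans-fused, formyl α on C4) | C=C1CC[C@H]2[C@](C)(C=O)CC(OCC)=C[C@]2(C)[C@H]1CC[C@@H](C)CC(=O)OC | intermediate
18 | hydrazone of aldehyde 17 (CH=N–NH2 on C4) | C=C1CC[C@H]2[C@](C)(/C=N/N)CC(OCC)=C[C@]2(C)[C@H]1CC[C@@H](C)CC(=O)OC | intermediate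
19 | (3R)-5-[(1S,4aS,8aS)-7-ethoxy-5,5,8a-trimethyl-2-methylidene-1,2,3,4,4a,5,6,8a-octahydronaphthalen-1-yl]-3-methylpentanoic acid | C=C1CC[C@H]2C(C)(C)CC(OCC)=C[C@]2(C)[C@H]1CC[C@@H](C)CC(=O)O | intermediate
20 | (3R)-3-methyl-5-[(1S,4aS,8aS)-5,5,8a-trimethyl-2-methylidene-7-oxodecahydronaphthalen-1-yl]pentanoic acid | C=C1CC[C@H]2C(C)(C)CC(=O)C[C@]2(C)[C@H]1CC[C@@H](C)CC(=O)O | intermediate
21 | (3R)-5-[(1S,4aS,7R,8aS)-7-hydroxy-5,5,8a-trimethyl-2-methylidenedecahydronaphthalen-1-yl]-3-methylpentanoic acid | C=C1CC[C@H]2C(C)(C)C[C@@H](O)C[C@]2(C)[C@H]1CC[C@@H](C)CC(=O)O | intermediate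
22 | acetic mixed anhydride of the 2β-acetoxy acid | C=C1CC[C@H]2C(C)(C)C[C@@H](OC(C)=O)C[C@]2(C)[C@H]1CC[C@@H](C)CC(=O)OC(C)=O | intermediate
23 | (3R)-5-[(1S,4aS,7R,8aS)-7-(acetyloxy)-5,5,8a-trimethyl-2-methylidenedecahydronaphthalen-1-yl]-3-methylpentanoic acid | C=C1CC[C@H]2C(C)(C)C[C@@H](OC(C)=O)C[C@]2(C)[C@H]1CC[C@@H](C)CC(=O)O | target

**Totals**
Total step count: 13. Longest linear sequence: 12 steps (steps 1, 2 and 4–13, from 1 to 23).

**Steps most likely to fail**

Step 10. The exo mode or the other face of the diene may compete, giving cis-fused or ring-fusion-inverted decalins, and the Lewis acid may degrade the enol ether before ring closure. The fallback sets out from 16 and comes back at 17. It replaces substrate control by reagent control: the cycloaddition is run under a chiral oxazaborolidinium triflimide (a protonated diphenylprolinol-derived B-aryl oxazaborolidine), a catalyst class that accepts 2-substituted enals and 2-oxygenated dienes. Its enantiomer is chosen so that its facial preference is matched with that of C9. This fallback makes no new compound (F0).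

Step 4. Deprotonation may be unselective between the γ-positions, the electrophile may enter at the γ-carbon or from the wrong face, and the aza-dienolate may attack the ester of the iodide. The fallback sets out from iodide 3 and comes back at aldehyde 9, using Evans alkylation instead of the hydrazone method. Commercial geranic acid is converted through its pivaloyl mixed anhydride and lithiated (4S)-4-benzyl-1,3-oxazolidin-2-one into (4S)-4-benzyl-3-[(2E)-3,7-dimethylocta-2,6-dienoyl]-1,3-oxazolidin-2-one F1. Its sodium dienolate (NaN(SiMe3)2, THF, −78 °C) is alkylated at the α-carbon by 3 on the face away from the benzyl group, which should give methyl (3R,6S)-6-{[(4S)-4-benzyl-2-oxo-1,3-oxazolidin-3-yl]carbonyl}-3,11-dimethyl-7-methylidenedodec-10-enoate F2. LiSEt then gives methyl (3R,6S)-6-[(ethylsulfanyl)carbonyl]-3,11-dimethyl-7-methylidenedodec-10-enoate F3, and Fukuyama reduction (Et3SiH, Pd/C) gives 9.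

Step 11. The hindered neopentyl hydrazone may be reduced incompletely, the exocyclic double bond may migrate in hot base, and acyl hydrazide formation at the ester may hold material back. The fallback sets out from 17 and comes back at 20, using radical deoxygenation instead of the Wolff–Kishner reduction. NaBH4 in MeOH at 0 °C reduces the aldehyde to methyl (3R)-5-[(1S,4aR,5R,8aR)-7-ethoxy-5-(hydroxymethyl)-5,8a-dimethyl-2-methylidene-1,2,3,4,4a,5,6,8a-octahydronaphthalen-1-yl]-3-methylpentanoate F4. Phenyl chlorothionoformate with pyridine and DMAP gives its O-phenyl thionocarbonate F5. Barton–McCombie reduction (Bu3SnH, AIBN, toluene, 110 °C) gives methyl (3R)-5-[(1S,4aS,8aS)-7-ethoxy-5,5,8a-trimethyl-2-methylidene-1,2,3,4,4a,5,6,8a-octahydronaphthalen-1-yl]-3-methylpentanoate F6. LiOH in aqueous THF followed by 1 M HCl then gives 20.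

**Further compounds**
F0 | step 10 | none | none
F1 | step 4 | (4S)-4-benzyl-3-[(2E)-3,7-dimethylocta-2,6-dienoyl]-1,3-oxazolidin-2-one | O=C1OC[C@H](Cc2ccccc2)N1C(=O)/C=C(\C)CCC=C(C)C
F2 | step 4 | methyl (3R,6S)-6-{[(4S)-4-benzyl-2-oxo-1,3-oxazolidin-3-yl]carbonyl}-3,11-dimethyl-7-methylidenedodec-10-enoate | O=C1OC[C@H](Cc2ccccc2)N1C(=O)[C@@H](CC[C@@H](C)CC(=O)OC)C(=C)CCC=C(C)C
F3 | step 4 | methyl (3R,6S)-6-[(ethylsulfanyl)carbonyl]-3,11-dimethyl-7-methylidenedodec-10-enoate | CCSC(=O)[C@@H](CC[C@@H](C)CC(=O)OC)C(=C)CCC=C(C)C
F4 | step 11 | methyl (3R)-5-[(1S,4aR,5R,8aR)-7-ethoxy-5-(hydroxymethyl)-5,8a-dimethyl-2-methylidene-1,2,3,4,4a,5,6,8a-octahydronaphthalen-1-yl]-3-methylpentanoate | C=C1CC[C@H]2[C@](C)(CO)CC(OCC)=C[C@]2(C)[C@H]1CC[C@@H](C)CC(=O)OC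
F5 | step 11 | O-phenyl thionocarbonate of F4 | C=C1CC[C@H]2[C@](C)(COC(=S)Oc3ccccc3)CC(OCC)=C[C@]2(C)[C@H]1CC[C@@H](C)CC(=O)OC
F6 | step 11 | methyl (3R)-5-[(1S,4aS,8aS)-7-ethoxy-5,5,8a-trimethyl-2-methylidene-1,2,3,4,4a,5,6,8a-octahydronaphthalen-1-yl]-3-methylpentanoate | C=C1CC[C@H]2C(C)(C)CC(OCC)=C[C@]2(C)[C@H]1CC[C@@H](C)CC(=O)OC
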